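## The problem

Kaempferol 3,7-di-O-sulfate (17) is a flavonol in which benzo ring A is fused to the pyranone ring C, the 4-hydroxyphenyl ring B sits on C2, and oxygens stand on C3, C5, C7 and C4'. It has no stereocenter; the only stereochemical element met on the way is the geometry of a tetrasubstituted alkene in an open-chain precursor. The central task is to tell four oxygens apart: O3 and O7 carry hydrogen sulfate, while O5 and O4' remain free. The sulfate monoesters are the fragile groups, the enol-type one on O3 most of all, because acid (their own included) cleaves them; they must go on late and be followed only by neutral operations. The 5-OH is locked in a hydrogen bond to the C4 carbonyl and is the least reactive hydroxyl, so it can protect itself, whereas the 4'-OH is reactive and needs a group that leaves under neutral conditions after sulfation. O3 is the oxygen that most flavone syntheses add afterwards by oxidation, and carrying it from the first C–C bond avoids oxidizing an electron-rich flavone. The feature that enables the key step is C4a: all three ring A oxygens activate it at once (it is ortho to O1 and O5 and para to O7), and in a symmetric 3,5-dialkoxyphenyl ether the two carbons of this kind are interchangeable, so an acyl carbon (C4) tethered through O1 can close only the wanted ring.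

## Retrosynthesis

**Freeing the acid and O4' (17 from 16 from 15).** No skeletal bond is cut. The free acid 17 is released only at the very end from the stable disodium salt 16, and 16 comes from the 4'-O-benzyl ether 15 by hydrogenolysis. Benzyl is chosen for O4' because its removal is neutral. An acid-labile group would cost the sulfates, and a base-labile acyl group would not survive the enolate and saponification steps earlier on.

**The two S–O bonds (15 from 13).** Cutting both sulfate S–O bonds leads to 4'-O-benzylkaempferol (13). The forward step relies on the known order of reactivity of flavonol hydroxyls towards sulfur trioxide–amine complexes: the 7-OH and 3-OH react, the chelated 5-OH does not. Protecting O5 separately would require two different groups on ring A, and that would destroy the symmetry the ring closure depends on.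

**Three O–allyl bonds (13 from 12).** The hydroxyls on C3, C5 and C7 are masked as allyl ethers in flavone 12. Allyl is removed by zerovalent palladium without touching the benzyl ether, and one kind of group on both ring A oxygens keeps the aryloxy ring symmetric.

**C4–C4a, the key cut (12 from 10).** Opening ring C at C4–C4a gives the acrylic acid 10, which carries every oxygen of the target. The neighbouring cut at O1–C2 would require an acylphloroglucinol with three differentiated oxygens and a C-acylation of phloroglucinol. The C4–C4a cut lets ring A enter as a symmetric phenol, and the ring closure cannot give a regioisomer. The forward reaction needs an acyl cation equivalent mild enough for three allyl ethers and a benzyl ether, and it needs the carboxyl cis to the aryloxy group, which is the E geometry of 10.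

**The vinyl–O bond C2–O1 (10 from 9, 9 from 8 and 3).** Acid 10 comes from its methyl ester 9. Cutting the bond between the alkene carbon and the aryloxy oxygen gives the enol triflate 8 and 3,5-bis(allyloxy)phenol (3). Adding a phenol to an arylpropiolate would give the same kind of ether more simply, but without O3. The enol triflate of an α-alkoxy β-keto ester keeps O3 and is open to addition–elimination by the phenoxide.

**The C2–C3 bond (8 from 7, 7 from 5 and 6).** Triflate 8 is the enol derivative of keto ester 7. A crossed Claisen cut between the carbons that become C2 and C3 gives methyl 2-(allyloxy)acetate (5) and 4-(benzyloxy)benzoyl chloride (6). The acid chloride is preferred to the corresponding methyl ester because it acylates the enolate at −78 °C, before an α-allyloxy ester enolate can rearrange or condense with itself.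

**The simple ethers (5 from 4 and 2; 3 from 1 and 2).** Ester 5 is the allyl ether of methyl glycolate (4). Phenol 3 is the bis-allyl ether of phloroglucinol (1), made with two equivalents of allyl bromide (2) in a statistical etherification. That step is the price paid for a symmetric ring A.

## Roads not taken

Alternative 1: ring A by biomimetic Claisen folding. The cut is C4a–C5 (the same as C4a–C8a by symmetry), so ring A would be built from the open-chain methyl (E)-9-[4-(benzyloxy)phenyl]-3,5,7-trioxonon-8-enoate A1. In the forward step Mg(OMe)2 or methanolic KOH would drive the C6 carbanion of A1 onto the ester carbonyl, and enolization would give 4-O-benzylnaringenin chalcone A2.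
- Merits: ring A needs no protecting groups and no statistical etherification, and the route would join the chosen one at 13. In these respects it is better than the chosen plan.
- Weak points: A1 must be assembled by polyanion chemistry. It can also fold by the aldol mode to a resorcylate, lactonize to a pyranone, or add methoxide to its enone. The product A2 has neither ring C nor O3. One-step oxidative cyclization of a 2'-hydroxychalcone to a flavonol tends to give aurones when the 6'-position bears oxygen, as here, so several steps of ring closure, C3 oxidation and dehydrogenation on a free phloroglucinol would follow.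
- Comparison: the chosen plan buys ring A and spends its key step on the one ring that must be made, with O3 and the oxidation level of ring C already in place.

Alternative 2: three-component carbonylative annulation. The cuts are C4a–C4, C4–C3 and O1–C2. 2-Iodo-5-(methoxymethoxy)benzene-1,3-diol A3, carbon monoxide and 1-(benzyloxy)-4-ethynylbenzene A4 would be joined by PdCl2(PPh3)2 in diethylamine, and the open-chain coupling product would close in the flask to 4'-benzyloxy-5-hydroxy-7-(methoxymethoxy)flavone A5.
- Merits: three bonds and ring C form in one catalytic step, the plan is convergent, the alkyne A4 is easy to obtain, the 5-OH is already free, and O7 and O4' are differentiated. In bond economy and in step count to the flavone skeleton this road is better than the chosen one, and it would be preferred for a target without O3.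
- Weak points: O3 is missing and would have to be added to A5 by C3 metalation–oxidation or epoxidation, with the 5-OH free or protected in an extra step. The 5-exo closure to an aurone competes with the 6-endo closure. A3 is an electron-rich, doubly ortho-substituted aryl iodide, and it also comes from a statistical protection of phloroglucinol.
- Comparison: the chosen plan sets against the shorter skeleton synthesis an O3 that is present from the first C–C bond, no late oxidation, and a ring closure with no competing mode.

Alternative 3: trifluorobenzoyl acylation and SNAr annulation. The cuts are C3–C4 and C8a–O1, with ring A carried as a trifluorophenyl group. The lithium enolate of 1-[4-(benzyloxy)phenyl]-2-[(4-methoxybenzyl)oxy]ethan-1-one A6 would be C-acylated by 2,4,6-trifluorobenzoyl chloride A7. On warming with K2CO3 an enolate oxygen of the resulting diketone would displace an ortho fluoride and give 4'-benzyloxy-5,7-difluoro-3-(4-methoxybenzyloxy)flavone A8.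
- Merits: O3 is carried from the start, as in the chosen plan. The two ortho fluorines of A7 are equivalent, so the closure is regiochemically safe. No acid-sensitive push-pull alkene is involved, and stepwise displacement of the fluorides could tell O5 from O7. In these points it equals or betters the chosen plan.
- Weak points: both ring A oxygens must be put into A8 after ring closure by two substitutions on a flavone, which alkoxides can also open at C2. The second substitution is on a ring deactivated by the first alkoxy group, and the order of C5 against C7 is not assured. O-acylation of the enolate of A6 by A7 may compete. These add at least two or three steps.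
- Comparison: for this target O5 need not be told from O7 by a protecting group, since the hydrogen bond does it, so the chosen plan takes ring A with its oxygens in place from phloroglucinol.

Key step: step 7

Assumption: the target is taken as drawn, the free bis(hydrogen sulfate). Because such acids hydrolyse in their own solution, 17 is liberated only in the last step from the stable disodium salt 16, in the cold, and freeze-dried at once.

## Route

Step 1
Reactants: 1 phloroglucinol; 2 allyl bromide
Product: 3 3,5-bis(allyloxy)phenol
Conditions: allyl bromide (2.0 equiv), K2CO3 (2.2 equiv), DMF, 0 °C to rt; chromatography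
Reagents that add atoms: allyl bromide (second equivalent), C=CCBr
Why: Twofold Williamson ether synthesis; in DMF with carbonate the phenoxide oxygens should be alkylated in preference to the ring carbons, and two equivalents of 2 should make the bis-ether the main component of a statistical mixture, from which it is separated while the mono-ether is returned to the reaction.

Step 2
Reactants: 4 methyl glycolate; 2 allyl bromide
Product: 5 methyl 2-(allyloxy)acetate
Conditions: NaH, THF, 0 °C; allyl bromide, Bu4NI (cat.), 0 °C to rt
Reagents that add atoms: none
Why: Williamson ether synthesis on the sodium alkoxide of 4; at 0 °C O-alkylation by the reactive allylic bromide should outrun transesterification between glycolate molecules.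

Step 3
Reactants: 5 methyl 2-(allyloxy)acetate; 6 4-(benzyloxy)benzoyl chloride
Product: 7 methyl 2-(allyloxy)-3-[4-(benzyloxy)phenyl]-3-oxopropanoate (racemic)
Conditions: LiN(SiMe3)2 (2.1 equiv), THF, −78 °C, 5 (2.1 equiv); then 6 (1.0 equiv), −78 °C; 1 M HCl quench at −78 °C
Reagents that add atoms: none
Why: Crossed Claisen condensation (C-acylation of a lithium ester enolate by an aroyl chloride); two equivalents of enolate are used because the product is deprotonated as it forms, and the acid chloride reacts at −78 °C, below the temperature at which an α-allyloxy ester enolate undergoes [2,3]-Wittig rearrangement or self-condensation; the stereocenter is racemic and is removed in step 4.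

Step 4
Reactants: 7 methyl 2-(allyloxy)-3-[4-(benzyloxy)phenyl]-3-oxopropanoate
Product: 8 methyl (E)-2-(allyloxy)-3-[4-(benzyloxy)phenyl]-3-(trifluoromethanesulfonyloxy)acrylate (triflate cis to the ester)
Conditions: NaH, CH2Cl2, 0 °C; Tf2O, −78 °C to 0 °C
Reagents that add atoms: trifluoromethanesulfonic anhydride, O=S(=O)(OS(=O)(=O)C(F)(F)F)C(F)(F)F
Why: Enol triflate formation by O-sulfonylation of a β-keto ester enolate; in the non-coordinating solvent the sodium enolate is chelated between the ketone and ester oxygens, so the triflate should end up cis to the ester (E by the sequence rules), and the enolate is kept at or below 0 °C so that it is trapped before any sigmatropic shift of the O-allyl group.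

Step 5
Reactants: 8 methyl (E)-2-(allyloxy)-3-[4-(benzyloxy)phenyl]-3-(trifluoromethanesulfonyloxy)acrylate; 3 3,5-bis(allyloxy)phenol
Product: 9 methyl (E)-2-(allyloxy)-3-[4-(benzyloxy)phenyl]-3-[3,5-bis(allyloxy)phenoxy]acrylate (aryloxy cis to the ester)
Conditions: Cs2CO3, DMF, 0 °C to rt
Reagents that add atoms: none
Why: Nucleophilic vinylic substitution by addition–elimination, known for β-sulfonyloxy and β-halo acrylates with phenoxides; the phenoxide of 3 adds to the β-carbon, which is activated by the ester and the triflate, and triflate leaves from the short-lived ester enolate with retention, so carboxyl and aryloxy stay cis; the geometry is not critical because step 7 equilibrates it.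

Step 6
Reactants: 9 methyl (E)-2-(allyloxy)-3-[4-(benzyloxy)phenyl]-3-[3,5-bis(allyloxy)phenoxy]acrylate
Product: 10 (E)-2-(allyloxy)-3-[4-(benzyloxy)phenyl]-3-[3,5-bis(allyloxy)phenoxy]acrylic acid
Conditions: LiOH·H2O (3 equiv), THF/MeOH/H2O, rt to 40 °C; then cold 1 M HCl to pH 3
Reagents that add atoms: lithium hydroxide, [Li+].[OH-]
Why: Saponification of a methyl ester; β-aryloxyacrylates are classically hydrolysed by aqueous hydroxide without loss of the aryloxy group, and a brief, cold acidification to pH 3 should leave the push-pull enol ether intact.

Step 7
Reactants: 10 (E)-2-(allyloxy)-3-[4-(benzyloxy)phenyl]-3-[3,5-bis(allyloxy)phenoxy]acrylic acid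
Product: 12 3,5,7-tris(allyloxy)-4'-(benzyloxy)flavone, via mixed trifluoroacetic anhydride 11 (not isolated)
Conditions: (CF3CO)2O (1.5 equiv), CH2Cl2, 0 °C to rt
Reagents that add atoms: none
Why: Trifluoroacetic anhydride converts 10 into the mixed anhydride 11, which ionizes with loss of trifluoroacetate to an acylium ion stabilized through the alkene by the aryloxy and 4-benzyloxyphenyl donors; the ring carbon next to the ether oxygen, activated also by both allyloxy groups, attacks it and loses a proton, forming C4–C4a. The closest known reaction type is the acid-mediated intramolecular Friedel–Crafts acylation of β-aryloxycinnamic acids to flavones. Ring C is closed in the 6-exo-trig mode at the acyl carbon of 11 (6-exo-dig if the free acylium ion is the electrophile). No stereocenter is formed. Site selectivity rests on the substrate: the aryloxy ring is symmetric, so both carbons flanking the ether oxygen give the same product, and the carbon para to that oxygen is out of reach of the tether. Only the E acid has carboxyl cis to aryloxy, but any Z isomer should equilibrate under the trifluoroacetic acid formed, by protonation at the α-carbon to an oxocarbenium ion and rotation. Ring closure within the molecule should be faster than trifluoroacetylation of the ring by the slight excess of anhydride at 0 °C, and the new carbonyl deactivates ring A against a second acylation. The conditions are mild enough for the allyl and benzyl ethers.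

Step 8
Reactants: 12 3,5,7-tris(allyloxy)-4'-(benzyloxy)flavone
Product: 13 4'-O-benzylkaempferol (2-[4-(benzyloxy)phenyl]-3,5,7-trihydroxy-4H-chromen-4-one)
Conditions: Pd(PPh3)4 (5 mol %), morpholine (10 equiv), THF, rt
Reagents that add atoms: none
Why: Tsuji–Trost-type deallylation; zerovalent palladium ionizes each allyl aryl or allyl enol ether to a π-allyl complex and the phenoxide, morpholine captures the allyl group, and a benzyl ether is inert to zerovalent palladium in the absence of hydrogen.

Step 9
Reactants: 13 4'-O-benzylkaempferol
Product: 15 disodium 4'-O-benzylkaempferol 3,7-bis(sulfate), via bis(pyridinium) 3,7-bis(sulfate) 14 (not isolated)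
Conditions: SO3·pyridine (4 equiv), pyridine, rt to 40 °C; then aq NaHCO3 to pH 8; reversed-phase chromatography
Reagents that add atoms: sulfur trioxide–pyridine complex (one per sulfate), O=S(=O)=O.c1ccncc1; sodium hydrogen carbonate, [Na+].OC([O-])=O
Why: O-sulfation of phenols with a sulfur trioxide–amine complex; the acidic 7-OH and the 3-OH react, the 5-OH locked in a hydrogen bond to the C4 carbonyl is known to resist this reagent under mild conditions, and O4' is blocked as its benzyl ether.

Step 10
Reactants: 15 disodium 4'-O-benzylkaempferol 3,7-bis(sulfate)
Product: 16 disodium kaempferol 3,7-bis(sulfate)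
Conditions: H2 (1 atm), Pd/C (10% palladium metal on carbon), MeOH/H2O, rt
Reagents that add atoms: none
Why: Hydrogenolysis of an aryl benzyl ether; aryl sulfate monoester salts are stable to neutral hydrogenolysis, and the 2,3-double bond of a flavonol, being part of a vinylogous ester, should not be reduced at 1 atm.

Step 11
Reactants: 16 disodium kaempferol 3,7-bis(sulfate)
Product: 17 kaempferol 3,7-di-O-sulfate
Conditions: sulfonic acid cation-exchange resin (H+ form), H2O, 0–5 °C; immediate freeze-drying
Reagents that add atoms: none
Why: Cation exchange; sodium is taken up by the resin and the free bis(hydrogen sulfate) is collected cold and freeze-dried at once, because it is a strong acid that catalyses its own hydrolysis on standing in solution.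

## Compound list

1 | phloroglucinol (benzene-1,3,5-triol) | Oc1cc(O)cc(O)c1 | starting material
2 | allyl bromide | C=CCBr | starting material
3 | 3,5-bis(allyloxy)phenol | Oc1cc(OCC=C)cc(OCC=C)c1 | intermediate
4 | methyl glycolate | COC(=O)CO | starting material
5 | methyl 2-(allyloxy)acetate | COC(=O)COCC=C | intermediate
6 | 4-(benzyloxy)benzoyl chloride | O=C(Cl)c1ccc(OCc2ccccc2)cc1 | starting material
7 | methyl 2-(allyloxy)-3-[4-(benzyloxy)phenyl]-3-oxopropanoate (racemic) | COC(=O)C(OCC=C)C(=O)c1ccc(OCc2ccccc2)cc1 | intermediate
8 | methyl (E)-2-(allyloxy)-3-[4-(benzyloxy)phenyl]-3-(trifluoromethanesulfonyloxy)acrylate | COC(=O)/C(OCC=C)=C(\OS(=O)(=O)C(F)(F)F)c1ccc(OCc2ccccc2)cc1 | intermediate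
9 | methyl (E)-2-(allyloxy)-3-[4-(benzyloxy)phenyl]-3-[3,5-bis(allyloxy)phenoxy]acrylate | COC(=O)/C(OCC=C)=C(\Oc1cc(OCC=C)cc(OCC=C)c1)c1ccc(OCc2ccccc2)cc1 | intermediate
10 | (E)-2-(allyloxy)-3-[4-(benzyloxy)phenyl]-3-[3,5-bis(allyloxy)phenoxy]acrylic acid | OC(=O)/C(OCC=C)=C(\Oc1cc(OCC=C)cc(OCC=C)c1)c1ccc(OCc2ccccc2)cc1 | intermediate
11 | (E)-2-(allyloxy)-3-[4-(benzyloxy)phenyl]-3-[3,5-bis(allyloxy)phenoxy]acrylic trifluoroacetic anhydride | O=C(OC(=O)C(F)(F)F)/C(OCC=C)=C(\Oc1cc(OCC=C)cc(OCC=C)c1)c1ccc(OCc2ccccc2)cc1 | intermediate (not isolated)
12 | 3,5,7-tris(allyloxy)-4'-(benzyloxy)flavone | O=c1c(OCC=C)c(-c2ccc(OCc3ccccc3)cc2)oc2cc(OCC=C)cc(OCC=C)c12 | intermediate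
13 | 4'-O-benzylkaempferol | O=c1c(O)c(-c2ccc(OCc3ccccc3)cc2)oc2cc(O)cc(O)c12 | intermediate
14 | bis(pyridinium) 4'-O-benzylkaempferol 3,7-bis(sulfate) | O=c1c(OS(=O)(=O)[O-])c(-c2ccc(OCc3ccccc3)cc2)oc2cc(OS(=O)(=O)[O-])cc(O)c12.c1cc[nH+]cc1.c1cc[nH+]cc1 | intermediate (not isolated)
15 | disodium 4'-O-benzylkaempferol 3,7-bis(sulfate) | O=c1c(OS(=O)(=O)[O-])c(-c2ccc(OCc3ccccc3)cc2)oc2cc(OS(=O)(=O)[O-])cc(O)c12.[Na+].[Na+] | intermediate
16 | disodium kaempferol 3,7-bis(sulfate) | O=c1c(OS(=O)(=O)[O-])c(-c2ccc(O)cc2)oc2cc(OS(=O)(=O)[O-])cc(O)c12.[Na+].[Na+] | intermediate
17 | kaempferol 3,7-di-O-sulfate | O=c1c(OS(=O)(=O)O)c(-c2ccc(O)cc2)oc2cc(OS(=O)(=O)O)cc(O)c12 | target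

## Step count and risks

Total step count: 11. Longest linear sequence: 10 steps (steps 2 to 11, from methyl glycolate 4); step 1 is the only step off the main line.

**Step 7 (key step).** The most likely failures are trifluoroacetylation of the electron-rich aryloxy ring in competition with ring closure; an acid-induced [3,3] shift or loss of the allyl group on the enol oxygen, since 11 is a 2-acyl allyl vinyl ether; and solvolytic loss of the aryloxy group from the protonated alkene. The fallback changes how the acyl cation is made. Acid 10 would be converted with 1-chloro-N,N,2-trimethylprop-1-en-1-amine in CH2Cl2 at 0 °C, under neutral conditions, into (E)-2-(allyloxy)-3-[4-(benzyloxy)phenyl]-3-[3,5-bis(allyloxy)phenoxy]acryloyl chloride F1. This isolated acyl chloride would be ionized by SnCl4 at −78 °C in the presence of 2,6-di-tert-butylpyridine, the classical acyl chloride Friedel–Crafts closure, with no protic acid and no trifluoroacetyl donor in the flask. The sequence returns to the route at 12.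

**Step 5.** The phenoxide may attack the sulfur of the triflate instead of the β-carbon, which would transfer the triflyl group to 3 and return the enolate of 7. Addition to the hindered, donor-substituted β-carbon may also be slow. The fallback changes the electrophile class so that no sulfur centre is present. Keto ester 7 would be chlorodehydroxylated with the Vilsmeier reagent from oxalyl chloride and DMF in CH2Cl2 to methyl (E)-2-(allyloxy)-3-[4-(benzyloxy)phenyl]-3-chloroacrylate F2 (either alkene isomer is usable). This vinylogous acid chloride would be substituted by 3 with K2CO3 and catalytic DABCO in DMF, the classical route from β-chloroacrylates to β-aryloxyacrylates. The sequence returns to the route at 9.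

**Step 3.** The lithium enolate of 5 may undergo [2,3]-Wittig rearrangement or condense with unreacted 5 if the acylation lags, and O-acylation may compete. The fallback replaces the free enolate by a neutral nucleophile. Ester 5 would be enolized with LiN(SiMe3)2 in the presence of Me3SiCl at −78 °C, so that the enolate is trapped as it forms, giving the ketene silyl acetal (Z)-{[2-(allyloxy)-1-methoxyethenyl]oxy}trimethylsilane F3. F3 would be C-acylated by 6 under TiCl4 in CH2Cl2 at −78 °C, a Mukaiyama-type Claisen condensation. The sequence returns to the route at 7.

**Step 9.** Sulfation may stop short at the hindered, hydrogen-bonded 3-OH, or with more reagent may begin to reach O5; the resulting mixtures of anionic products are hard to separate. The fallback uses protected sulfate diesters, which are neutral and can be purified on silica. Triol 13 would be deprotonated with NaN(SiMe3)2 (2 equiv, the 7-OH and 3-OH being the more acidic) in THF and treated with 2,2-dimethylpropyl chlorosulfate to give 2-[4-(benzyloxy)phenyl]-5-hydroxy-4-oxo-4H-chromene-3,7-diyl bis(2,2-dimethylpropyl) bis(sulfate) F4. After chromatography, both neopentyl groups would be removed by NaN3 in DMF at 60–70 °C (substitution at the neopentyl carbon with the aryl sulfate as leaving group). This gives the disodium salt directly and returns to the route at 15.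

## Further compounds

F1 | step 7 | (E)-2-(allyloxy)-3-[4-(benzyloxy)phenyl]-3-[3,5-bis(allyloxy)phenoxy]acryloyl chloride | O=C(Cl)/C(OCC=C)=C(\Oc1cc(OCC=C)cc(OCC=C)c1)c1ccc(OCc2ccccc2)cc1
F2 | step 5 | methyl (E)-2-(allyloxy)-3-[4-(benzyloxy)phenyl]-3-chloroacrylate | COC(=O)/C(OCC=C)=C(\Cl)c1ccc(OCc2ccccc2)cc1
F3 | step 3 | (Z)-{[2-(allyloxy)-1-methoxyethenyl]oxy}trimethylsilane | CO/C(O[Si](C)(C)C)=C/OCC=C
F4 | step 9 | 2-[4-(benzyloxy)phenyl]-5-hydroxy-4-oxo-4H-chromene-3,7-diyl bis(2,2-dimethylpropyl) bis(sulfate) | O=c1c(OS(=O)(=O)OCC(C)(C)C)c(-c2ccc(OCc3ccccc3)cc2)oc2cc(OS(=O)(=O)OCC(C)(C)C)cc(O)c12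
A1 | alternative 1 | methyl (E)-9-[4-(benzyloxy)phenyl]-3,5,7-trioxonon-8-enoate | COC(=O)CC(=O)CC(=O)CC(=O)/C=C/c1ccc(OCc2ccccc2)cc1
A2 | alternative 1 | 4-O-benzylnaringenin chalcone, (E)-3-[4-(benzyloxy)phenyl]-1-(2,4,6-trihydroxyphenyl)prop-2-en-1-one | O=C(/C=C/c1ccc(OCc2ccccc2)cc1)c1c(O)cc(O)cc1O
A3 | alternative 2 | 2-iodo-5-(methoxymethoxy)benzene-1,3-diol | COCOc1cc(O)c(I)c(O)c1
A4 | alternative 2 | 1-(benzyloxy)-4-ethynylbenzene | C#Cc1ccc(OCc2ccccc2)cc1
A5 | alternative 2 | 4'-benzyloxy-5-hydroxy-7-(methoxymethoxy)flavone | O=c1cc(-c2ccc(OCc3ccccc3)cc2)oc2cc(OCOC)cc(O)c12
A6 | alternative 3 | 1-[4-(benzyloxy)phenyl]-2-[(4-methoxybenzyl)oxy]ethan-1-one | O=C(COCc1ccc(OC)cc1)c1ccc(OCc2ccccc2)cc1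
A7 | alternative 3 | 2,4,6-trifluorobenzoyl chloride | O=C(Cl)c1c(F)cc(F)cc1F
A8 | alternative 3 | 4'-benzyloxy-5,7-difluoro-3-(4-methoxybenzyloxy)flavone | O=c1c(OCc2ccc(OC)cc2)c(-c2ccc(OCc3ccccc3)cc2)oc2cc(F)cc(F)c12
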